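A flat stretch on a trace is easily taken for a flask that has stopped, yet a stopped flask and a balanced one print the same line, and you tell them apart by disturbing them.

| flask | Q | G | L | remark | time |
|---|---|---|---|---|---|
| dawn | 49 mM | 0.95 equiv | 2.8 mol% | the very flask that is asked about, followed so far |  |
| flask | 49 mM | 0.950 equiv | 2.8 mol% |  | 6.0 d |

dawn run (percent of the Q charged): time / h: J / % = 10.0: 33.5; 15.0: 32.1; 20.0: 30.0; 30.0: 25.8; 50.0: 22.6; 72.0: 23.6; 120: 22.2

(standard deviation of a reading: 0.5 percentage points)

- violet: at 6.0 d add G, 50.0% of the amount charged, then wait 40 h
- red: change nothing and wait 40 h more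
- green: at 6.0 d add L, 100% of the amount charged, then wait 40 h
- teal: at 6.0 d take out 90% of the J then present, then wait 40 h

- J that was removed still counts
- additions bring no volume worth counting

- J, in percent of the Q first charged, at 6.0 d
- which option adds most J ("none" when 2 percentage points or less is all one gets) (violet / red / green / teal / none)
- J present, with what was taken out counted in, in percent of the Q first charged, after red
- J present, with what was taken out counted in, in percent of the Q first charged, after teal

Climb the dawn run by its time scales, fastest first. J reads 33.5% at the first reading, 10.0 h, so that much of it is made within that time. J then falls for about 40.0 h, and from 50.0 h to 120 h it stays near a mean of 22.8%, which I also commit to for 6.0 d and after red. The wait of 40 h is about as long as that fall, so a disturbed flask has time to move, if it can.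

My own reckoning carries one quantity, the holding quotient W, which is cJ/(cQ·cG) on the flat stretch, the usual reaction quotient. If the fall carried J into unseen forms that keep their Q and G, then at least the peak reading stays bound, and W has a floor of 11.4 M⁻¹. Hold W there and take out 90% of the J in the flask: J regrows by 12 percentage points, so teal counts 35.3%. Violet's added G gives 9.1 points, less than teal, and green adds L, which stands nowhere in W. I choose teal.

The forecast says 22.8% now, 22.7% after red, 22.9% after teal and none as best, on the ground that “Removing J should not pull more through”; its teal lies below mine.

    Q + G ⇌ J (K = 32.0 M⁻¹, k = 2.49 M⁻¹ h⁻¹)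
    Q + G ⇌ E (K = 52.0 M⁻¹, k = 0.0602 M⁻¹ h⁻¹)
    J + D ⇌ E + D, rate k3*[D]*[J] forward; the back reaction follows from the equilibrium constant (k = 82.0 M⁻¹ h⁻¹)
    G + D → Z (k = 0.151 M⁻¹ h⁻¹)
    G + L → D + X (k = 1.34 M⁻¹ h⁻¹)

The flask gives 22.1% at 6.0 d and 22.1% after red, while teal is best at 36.3%, a gain of 14 points against 5.9 points for violet. At 144 h the flask holds J 22.1% and Q 42.0%, both in percent of the Q charged, and G 35.3% of its own charge, so W is 32.1 M⁻¹, above the floor of 11.4 M⁻¹. The second flask, charged with 83 mM of Q, ends at J 24.7% and has a W of 32.1 M⁻¹, about the same as the first flask's.

The earlier runs and the new flask are simulated for an exercise; noise was put on by code.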